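**Retrosynthetic overview**
1. The ester C–O bond is cut first: target 23 comes from silyl-protected ferulic acid 21 and core alcohol 18, in which C9-OH and the phenol are TIPS ethers.
2. The strategy rests on the ring O1–C2–C3–C3a–C7a with exocyclic C9 on C3. It is a chroman-4-one whose carbonyl carbon has been pushed out of the ring, so C3–C3a is made by a 1,2-shift of the aryl carbon from C=O to C3 (photo-Wolff contraction of 3-diazoflavanone 11 to ester 14; the ester carbon becomes C9).
3. Diazo ketone 11 comes from (2R)-flavanone 9, and 9 from chromone 7 plus arylboronic acid 8 by Pd-catalysed asymmetric conjugate arylation, which sets C2.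
4. Chromone 7 comes from 6-bromochromone 4 and allyl silyl ether 5 (B-alkyl Suzuki coupling); 4 comes from 2'-hydroxy-3'-methoxyacetophenone 1.
5. Ring order: both benzene rings are bought; the pyranone ring is closed in step 2 and contracted to the dihydrofuran in step 6.

Key step: step 6

Remark on the chemistry: the A-ring ketone is taken from 2'-hydroxy-3'-methoxyacetophenone, because acyl migration in a 4-alkylguaiacyl acetate (a Fries route from eugenol) is not regiochemically secure and an allyl group would not survive Pd(II); (S)-t-BuPyOx is assumed to give the 2R sense by analogy with cyclic enones, and the antipodal ligand is used if it does not.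

**Route**

Step 1
Reactants: 1 2'-hydroxy-3'-methoxyacetophenone
Product: 2 1-(5-bromo-2-hydroxy-3-methoxyphenyl)ethanone
Conditions: NBS (1.05 equiv), MeCN, 0 °C to rt
Reagents that add atoms: N-bromosuccinimide, O=C1CCC(=O)N1Br
Why: Electrophilic aromatic bromination should go cleanly at C5, the only position that is para to the free phenol and meta to the deactivating acetyl group.

Step 2
Reactants: 2 1-(5-bromo-2-hydroxy-3-methoxyphenyl)ethanone
Product: 4 6-bromo-8-methoxy-4H-chromen-4-one, via enaminone 3 (not isolated)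
Conditions: Me2NCH(OMe)2, toluene, 100 °C; then conc. HCl, CH2Cl2, 40 °C
Reagents that add atoms: N,N-dimethylformamide dimethyl acetal, COC(OC)N(C)C
Why: Enaminone formation from the methyl ketone followed by acid-mediated addition of the phenol and loss of dimethylamine is the standard chromone synthesis from 2-hydroxyacetophenones.

Step 3
Reactants: 4 6-bromo-8-methoxy-4H-chromen-4-one; 5 allyl tert-butyldimethylsilyl ether
Product: 7 6-[3-(tert-butyldimethylsilyloxy)propyl]-8-methoxy-4H-chromen-4-one, via B-alkyl borane 6 (not isolated)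
Conditions: 5 (1.3 equiv), 9-BBN-H (1.2 equiv), THF, 0 °C to rt; then 4, PdCl2(dppf) (5 mol %), aq K3PO4, DMF/THF, 50 °C
Reagents that add atoms: none
Why: Anti-Markovnikov hydroboration of the allyl ether and B-alkyl Suzuki–Miyaura coupling with the electron-poor aryl bromide should attach the three-carbon chain, with phosphate base and moderate temperature chosen to spare the chromone from ring opening.

Step 4
Reactants: 7 6-[3-(tert-butyldimethylsilyloxy)propyl]-8-methoxy-4H-chromen-4-one; 8 4-benzyloxy-3-methoxyphenylboronic acid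
Product: 9 (2R)-2-(4-benzyloxy-3-methoxyphenyl)-6-[3-(tert-butyldimethylsilyloxy)propyl]-8-methoxychroman-4-one
Conditions: Pd(OCOCF3)2 (5 mol %), (S)-t-BuPyOx (6 mol %), NH4PF6 (30 mol %), H2O (5 equiv), ClCH2CH2Cl, 60 °C
Reagents that add atoms: none
Why: Pd(II)/pyridine-oxazoline-catalysed asymmetric conjugate addition of an arylboronic acid to a chromone (aryl-Pd insertion, then protonolysis of the Pd enolate) should give the flavanone, the tert-butyl oxazoline differentiating the enone faces at insertion and so setting C2 as R.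

Step 5
Reactants: 9 (2R)-2-(4-benzyloxy-3-methoxyphenyl)-6-[3-(tert-butyldimethylsilyloxy)propyl]-8-methoxychroman-4-one
Product: 11 (2S)-2-(4-benzyloxy-3-methoxyphenyl)-6-[3-(tert-butyldimethylsilyloxy)propyl]-3-diazo-8-methoxychroman-4-one, via trifluoroacetyl ketone 10 (not isolated)
Conditions: LiHMDS (1.1 equiv), THF, −78 °C; CF3CO2CH2CF3, −78 °C; cold 1 M HCl work-up; then MsN3, Et3N, H2O (1 equiv), MeCN, rt
Reagents that add atoms: methanesulfonyl azide, CS(=O)(=O)N=[N+]=[N-]; 2,2,2-trifluoroethyl trifluoroacetate, O=C(OCC(F)(F)F)C(F)(F)F (its acyl group is present in 10 only and is lost again)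
Why: Detrifluoroacetylative (Danheiser) diazo transfer should work because the kinetic lithium enolate is C-acylated within minutes at −78 °C, before the aryloxide can be eliminated, and the activated diketone then passes its diazo group from the sulfonyl azide under mild amine base without touching C2 (the descriptor changes to S only because the diazo carbon outranks the aryl carbon).

Step 6
Reactants: 11 (2S)-2-(4-benzyloxy-3-methoxyphenyl)-6-[3-(tert-butyldimethylsilyloxy)propyl]-3-diazo-8-methoxychroman-4-one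
Product: 14 methyl (2R,3R)-2-(4-benzyloxy-3-methoxyphenyl)-5-[3-(tert-butyldimethylsilyloxy)propyl]-7-methoxy-2,3-dihydro-1-benzofuran-3-carboxylate, via ketene 12 (not isolated), via C3-epimeric ester 13 (not isolated)
Conditions: hν (350–370 nm), MeOH/THF, 0–10 °C; then NaOMe (0.3 equiv), MeOH, rt
Reagents that add atoms: methanol, CO
Why: Photochemical Wolff rearrangement with ring contraction: excitation of the diazo ketone, which the ring holds in the s-Z geometry, expels N2 in concert with the 1,2-shift of the aryl carbon (C4a of the chromanone) from the carbonyl carbon to C3, so that C3–C3a forms and the former carbonyl carbon leaves the ring as the ketene carbon (later C9). The closest known reaction type is the photolytic contraction of benzo-fused cyclic 2-diazo-1-ketones (2-diazo-1-tetralone to indane-1-carboxylates) with trapping of the ketene by an alcohol. The dihydrofuran ring O1–C2–C3–C3a–C7a is closed by migration and not by cyclisation: O1–C2, C2–C3 and O1–C7a are already present and the six-membered ring contracts through the new C3–C3a bond. Methanol adds to the ketene and the enol is protonated at C3, probably from the face opposite the C2 aryl group (cis ester), after which catalytic methoxide equilibrates C3 through the ester enolate to the trans isomer, so C3 is set under thermodynamic control by the C2 stereocentre, which takes no part in the rearrangement. The step needs migration to outrun the carbene pathways (O–H insertion into methanol, 1,2-hydride shift from C2 to the flavone); the concerted excited-state path of an s-Z cyclic diazo ketone and the high migratory aptitude of the alkoxy-substituted aryl carbon are relied on for this. During equilibration the aryloxide should not be expelled, because the C2–O1 bond lies near the nodal plane of the exocyclic enolate in the five-membered ring (the reverse of a 5-endo-trig closure).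

Step 7
Reactants: 14 methyl (2R,3R)-2-(4-benzyloxy-3-methoxyphenyl)-5-[3-(tert-butyldimethylsilyloxy)propyl]-7-methoxy-2,3-dihydro-1-benzofuran-3-carboxylate
Product: 15 [(2R,3S)-2-(4-benzyloxy-3-methoxyphenyl)-5-[3-(tert-butyldimethylsilyloxy)propyl]-7-methoxy-2,3-dihydro-1-benzofuran-3-yl]methanol
Conditions: LiAlH4, THF, 0 °C
Reagents that add atoms: none
Why: Hydride reduction of the methyl ester should give the C9 alcohol, the silyl and benzyl ethers being inert at 0 °C and C3 not being epimerised (the descriptor changes to 3S by priority only).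

Step 8
Reactants: 15 [(2R,3S)-2-(4-benzyloxy-3-methoxyphenyl)-5-[3-(tert-butyldimethylsilyloxy)propyl]-7-methoxy-2,3-dihydro-1-benzofuran-3-yl]methanol
Product: 16 4-[(2R,3S)-5-[3-(tert-butyldimethylsilyloxy)propyl]-3-(hydroxymethyl)-7-methoxy-2,3-dihydro-1-benzofuran-2-yl]-2-methoxyphenol
Conditions: H2 (1 atm), 10% Pd/C, EtOAc, rt, stopped at full conversion
Reagents that add atoms: none
Why: Catalytic hydrogenolysis should remove the aryl benzyl ether well before the cyclic benzylic C2–O1 bond is attacked, and the alkyl TBS ether is stable in ethyl acetate.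

Step 9
Reactants: 16 4-[(2R,3S)-5-[3-(tert-butyldimethylsilyloxy)propyl]-3-(hydroxymethyl)-7-methoxy-2,3-dihydro-1-benzofuran-2-yl]-2-methoxyphenol
Product: 17 (2R,3S)-5-[3-(tert-butyldimethylsilyloxy)propyl]-7-methoxy-2-[3-methoxy-4-(triisopropylsilyloxy)phenyl]-3-[(triisopropylsilyloxy)methyl]-2,3-dihydro-1-benzofuran
Conditions: TIPSCl (2.5 equiv), imidazole, DMAP (cat.), DMF, rt
Reagents that add atoms: triisopropylsilyl chloride, CC(C)[Si](Cl)(C(C)C)C(C)C
Why: Silylation of the phenol and the C9 alcohol in one operation puts the bulky, acid-resistant TIPS group on both hydroxyls that must stay masked.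

Step 10
Reactants: 17 (2R,3S)-5-[3-(tert-butyldimethylsilyloxy)propyl]-7-methoxy-2-[3-methoxy-4-(triisopropylsilyloxy)phenyl]-3-[(triisopropylsilyloxy)methyl]-2,3-dihydro-1-benzofuran
Product: 18 3-[(2R,3S)-7-methoxy-2-[3-methoxy-4-(triisopropylsilyloxy)phenyl]-3-[(triisopropylsilyloxy)methyl]-2,3-dihydro-1-benzofuran-5-yl]propan-1-ol
Conditions: CSA (10 mol %), MeOH/CH2Cl2, 0 °C
Reagents that add atoms: none
Why: Acid-catalysed methanolysis distinguishes silyl ethers by bulk, so the primary TBS ether should be solvolysed much faster than the alkyl and aryl TIPS ethers.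

Step 11
Reactants: 19 ferulic acid
Product: 21 (E)-3-[4-(tert-butyldimethylsilyloxy)-3-methoxyphenyl]prop-2-enoic acid, via silyl ester 20 (not isolated)
Conditions: TBSCl (2.2 equiv), imidazole, DMF, rt; then AcOH/THF/H2O, rt
Reagents that add atoms: tert-butyldimethylsilyl chloride, CC(C)(C)[Si](C)(C)Cl
Why: Bis-silylation of phenol and acid followed by selective hydrolysis of the labile silyl ester should leave the phenol-protected acid.

Step 12
Reactants: 18 3-[(2R,3S)-7-methoxy-2-[3-methoxy-4-(triisopropylsilyloxy)phenyl]-3-[(triisopropylsilyloxy)methyl]-2,3-dihydro-1-benzofuran-5-yl]propan-1-ol; 21 (E)-3-[4-(tert-butyldimethylsilyloxy)-3-methoxyphenyl]prop-2-enoic acid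
Product: 22 3-[(2R,3S)-7-methoxy-2-[3-methoxy-4-(triisopropylsilyloxy)phenyl]-3-[(triisopropylsilyloxy)methyl]-2,3-dihydro-1-benzofuran-5-yl]propyl (E)-3-[4-(tert-butyldimethylsilyloxy)-3-methoxyphenyl]prop-2-enoate
Conditions: EDC·HCl, DMAP, CH2Cl2, rt
Reagents that add atoms: none
Why: Steglich-type carbodiimide/DMAP esterification should acylate the only free hydroxyl without touching the E-alkene.

Step 13
Reactants: 22 3-[(2R,3S)-7-methoxy-2-[3-methoxy-4-(triisopropylsilyloxy)phenyl]-3-[(triisopropylsilyloxy)methyl]-2,3-dihydro-1-benzofuran-5-yl]propyl (E)-3-[4-(tert-butyldimethylsilyloxy)-3-methoxyphenyl]prop-2-enoate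
Product: 23 3-[(2R,3S)-2-(4-hydroxy-3-methoxyphenyl)-3-(hydroxymethyl)-7-methoxy-2,3-dihydro-1-benzofuran-5-yl]propyl (E)-3-(4-hydroxy-3-methoxyphenyl)prop-2-enoate
Conditions: TBAF/AcOH (1:1, 4 equiv), THF, 0 °C to rt
Reagents that add atoms: none
Why: Fluoride-mediated desilylation should remove all three silyl ethers, the acetic acid buffer keeping the phenols protonated so that the cinnamate ester is not cleaved and the 2-(4-hydroxyaryl) benzylic ether does not open through a quinone methide.

**Compound list**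
1 | 2'-hydroxy-3'-methoxyacetophenone | CC(=O)c1cccc(OC)c1O | starting material
2 | 1-(5-bromo-2-hydroxy-3-methoxyphenyl)ethanone | CC(=O)c1cc(Br)cc(OC)c1O | intermediate
3 | (E)-1-(5-bromo-2-hydroxy-3-methoxyphenyl)-3-(dimethylamino)prop-2-en-1-one | CN(C)/C=C/C(=O)c1cc(Br)cc(OC)c1O | intermediate
4 | 6-bromo-8-methoxy-4H-chromen-4-one | COc1cc(Br)cc2c(=O)ccoc12 | intermediate
5 | allyl tert-butyldimethylsilyl ether | C=CCO[Si](C)(C)C(C)(C)C | starting material
6 | 9-[3-(tert-butyldimethylsilyloxy)propyl]-9-borabicyclo[3.3.1]nonane | CC(C)(C)[Si](C)(C)OCCCB1C2CCCC1CCC2 | intermediate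
7 | 6-[3-(tert-butyldimethylsilyloxy)propyl]-8-methoxy-4H-chromen-4-one | COc1cc(CCCO[Si](C)(C)C(C)(C)C)cc2c(=O)ccoc12 | intermediate
8 | 4-benzyloxy-3-methoxyphenylboronic acid | COc1cc(B(O)O)ccc1OCc1ccccc1 | starting material
9 | (2R)-2-(4-benzyloxy-3-methoxyphenyl)-6-[3-(tert-butyldimethylsilyloxy)propyl]-8-methoxychroman-4-one | CC(C)(C)[Si](C)(C)OCCCc2cc(OC)c3c(c2)C(=O)C[C@H](c2ccc(OCc4ccccc4)c(OC)c2)O3 | intermediate
10 | (2R)-2-(4-benzyloxy-3-methoxyphenyl)-6-[3-(tert-butyldimethylsilyloxy)propyl]-8-methoxy-3-(trifluoroacetyl)chroman-4-one (C3 not defined, largely enolised) | CC(C)(C)[Si](C)(C)OCCCc2cc(OC)c3c(c2)C(=O)C(C(=O)C(F)(F)F)[C@H](c2ccc(OCc4ccccc4)c(OC)c2)O3 | intermediate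
11 | (2S)-2-(4-benzyloxy-3-methoxyphenyl)-6-[3-(tert-butyldimethylsilyloxy)propyl]-3-diazo-8-methoxychroman-4-one (C2 geometry as in 9) | CC(C)(C)[Si](C)(C)OCCCc2cc(OC)c3c(c2)C(=O)C(=[N+]=[N-])[C@H](c2ccc(OCc4ccccc4)c(OC)c2)O3 | intermediate
12 | 2-(4-benzyloxy-3-methoxyphenyl)-5-[3-(tert-butyldimethylsilyloxy)propyl]-7-methoxy-3-(oxomethylidene)-2,3-dihydro-1-benzofuran (ketene, C2 geometry as in 11) | CC(C)(C)[Si](C)(C)OCCCc2cc(OC)c3c(c2)C(=C=O)[C@H](c2ccc(OCc4ccccc4)c(OC)c2)O3 | intermediate
13 | methyl (2R)-2-(4-benzyloxy-3-methoxyphenyl)-5-[3-(tert-butyldimethylsilyloxy)propyl]-7-methoxy-2,3-dihydro-1-benzofuran-3-carboxylate, mixture of C3 epimers | CC(C)(C)[Si](C)(C)OCCCc2cc(OC)c3c(c2)C(C(=O)OC)[C@H](c2ccc(OCc4ccccc4)c(OC)c2)O3 | intermediate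
14 | methyl (2R,3R)-2-(4-benzyloxy-3-methoxyphenyl)-5-[3-(tert-butyldimethylsilyloxy)propyl]-7-methoxy-2,3-dihydro-1-benzofuran-3-carboxylate (trans) | CC(C)(C)[Si](C)(C)OCCCc2cc(OC)c3c(c2)[C@@H](C(=O)OC)[C@H](c2ccc(OCc4ccccc4)c(OC)c2)O3 | intermediate
15 | [(2R,3S)-2-(4-benzyloxy-3-methoxyphenyl)-5-[3-(tert-butyldimethylsilyloxy)propyl]-7-methoxy-2,3-dihydro-1-benzofuran-3-yl]methanol | CC(C)(C)[Si](C)(C)OCCCc2cc(OC)c3c(c2)[C@@H](CO)[C@H](c2ccc(OCc4ccccc4)c(OC)c2)O3 | intermediate
16 | 4-[(2R,3S)-5-[3-(tert-butyldimethylsilyloxy)propyl]-3-(hydroxymethyl)-7-methoxy-2,3-dihydro-1-benzofuran-2-yl]-2-methoxyphenol | CC(C)(C)[Si](C)(C)OCCCc2cc(OC)c3c(c2)[C@@H](CO)[C@H](c2ccc(O)c(OC)c2)O3 | intermediate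
17 | (2R,3S)-5-[3-(tert-butyldimethylsilyloxy)propyl]-7-methoxy-2-[3-methoxy-4-(triisopropylsilyloxy)phenyl]-3-[(triisopropylsilyloxy)methyl]-2,3-dihydro-1-benzofuran | CC(C)(C)[Si](C)(C)OCCCc2cc(OC)c3c(c2)[C@@H](CO[Si](C(C)C)(C(C)C)C(C)C)[C@H](c2ccc(O[Si](C(C)C)(C(C)C)C(C)C)c(OC)c2)O3 | intermediate
18 | 3-[(2R,3S)-7-methoxy-2-[3-methoxy-4-(triisopropylsilyloxy)phenyl]-3-[(triisopropylsilyloxy)methyl]-2,3-dihydro-1-benzofuran-5-yl]propan-1-ol | OCCCc2cc(OC)c3c(c2)[C@@H](CO[Si](C(C)C)(C(C)C)C(C)C)[C@H](c2ccc(O[Si](C(C)C)(C(C)C)C(C)C)c(OC)c2)O3 | intermediate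
19 | ferulic acid, (E)-3-(4-hydroxy-3-methoxyphenyl)prop-2-enoic acid | COc1cc(/C=C/C(=O)O)ccc1O | starting material
20 | tert-butyldimethylsilyl (E)-3-[4-(tert-butyldimethylsilyloxy)-3-methoxyphenyl]prop-2-enoate | COc1cc(/C=C/C(=O)O[Si](C)(C)C(C)(C)C)ccc1O[Si](C)(C)C(C)(C)C | intermediate
21 | (E)-3-[4-(tert-butyldimethylsilyloxy)-3-methoxyphenyl]prop-2-enoic acid | COc1cc(/C=C/C(=O)O)ccc1O[Si](C)(C)C(C)(C)C | intermediate
22 | 3-[(2R,3S)-7-methoxy-2-[3-methoxy-4-(triisopropylsilyloxy)phenyl]-3-[(triisopropylsilyloxy)methyl]-2,3-dihydro-1-benzofuran-5-yl]propyl (E)-3-[4-(tert-butyldimethylsilyloxy)-3-methoxyphenyl]prop-2-enoate | COc1cc(/C=C/C(=O)OCCCc2cc(OC)c3c(c2)[C@@H](CO[Si](C(C)C)(C(C)C)C(C)C)[C@H](c2ccc(O[Si](C(C)C)(C(C)C)C(C)C)c(OC)c2)O3)ccc1O[Si](C)(C)C(C)(C)C | intermediate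
23 | 3-[(2R,3S)-2-(4-hydroxy-3-methoxyphenyl)-3-(hydroxymethyl)-7-methoxy-2,3-dihydro-1-benzofuran-5-yl]propyl (E)-3-(4-hydroxy-3-methoxyphenyl)prop-2-enoate (CNP0149450.1) | COc1cc(/C=C/C(=O)OCCCc2cc(OC)c3c(c2)[C@@H](CO)[C@H](c2ccc(O)c(OC)c2)O3)ccc1O | target

**Step count**
Total steps: 13. Longest linear sequence: 12 steps (1 to 23 through steps 1–10, 12 and 13; step 11 is a one-step side branch).

**Steps most likely to fail**

Step 6 (key step). Loss of nitrogen may pass through a free carbene that inserts into the O–H bond of methanol, or takes the C2 hydrogen by a 1,2-hydride shift (which would give the flavone and destroy C2), faster than the aryl carbon migrates. Incomplete equilibration at C3 is a lesser concern. The fallback sets out from flavanone 9 and drops the diazo ketone altogether: iodine(III)-mediated oxidative ring contraction (PhI(OAc)2, cat. H2SO4, HC(OMe)3, rt), a known reaction of flavanones in which the in situ enol ether is attacked at C3 by the iodane and the same aryl carbon shifts with loss of iodobenzene to give the trans methyl ester. The acid is expected to remove the primary silyl ether, giving methyl (2R,3R)-2-(4-benzyloxy-3-methoxyphenyl)-5-(3-hydroxypropyl)-7-methoxy-2,3-dihydro-1-benzofuran-3-carboxylate F1, which is re-silylated (TBSCl, imidazole, DMF) and comes back to the route at 14.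

Step 5. β-Elimination of the ring aryloxide from the lithium enolate (ring opening to the chalcone phenoxide and reclosure) would erode the C2 configuration, and O- instead of C-acylation would stall the diazo transfer. The fallback sets out from 9 and avoids a free enolate: soft enolisation (TMSOTf, Et3N, CH2Cl2, 0 °C) gives (2R)-2-(4-benzyloxy-3-methoxyphenyl)-6-[3-(tert-butyldimethylsilyloxy)propyl]-8-methoxy-4-(trimethylsilyloxy)-2H-chromene F2, and electrophilic C-acylation of this neutral silyl enol ether with trifluoroacetic anhydride (CH2Cl2, 0 °C) comes back to the route at 10, which is treated with MsN3/Et3N as before.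

Step 4. Insertion may be slow with the electron-rich boronic acid (protodeboronation and homocoupling take over), facial discrimination may be insufficient, or the silyl ether may be partly lost in the aqueous ammonium hexafluorophosphate medium. The fallback sets out from 7 and 8 and replaces catalyst control by resolution: racemic rhodium(I)-catalysed 1,4-addition ([Rh(cod)OH]2, dioxane/H2O, 60 °C) gives racemic 2-(4-benzyloxy-3-methoxyphenyl)-6-[3-(tert-butyldimethylsilyloxy)propyl]-8-methoxychroman-4-one F3. Preparative chiral-phase chromatography then separates 9 from (2S)-2-(4-benzyloxy-3-methoxyphenyl)-6-[3-(tert-butyldimethylsilyloxy)propyl]-8-methoxychroman-4-one F4, which is returned to F3 by base-mediated racemisation; the route is rejoined at 9.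

Further compounds
F1 | step 6 | methyl (2R,3R)-2-(4-benzyloxy-3-methoxyphenyl)-5-(3-hydroxypropyl)-7-methoxy-2,3-dihydro-1-benzofuran-3-carboxylate | OCCCc2cc(OC)c3c(c2)[C@@H](C(=O)OC)[C@H](c2ccc(OCc4ccccc4)c(OC)c2)O3
F2 | step 5 | (2R)-2-(4-benzyloxy-3-methoxyphenyl)-6-[3-(tert-butyldimethylsilyloxy)propyl]-8-methoxy-4-(trimethylsilyloxy)-2H-chromene | CC(C)(C)[Si](C)(C)OCCCc2cc(OC)c3c(c2)C(O[Si](C)(C)C)=C[C@H](c2ccc(OCc4ccccc4)c(OC)c2)O3
F3 | step 4 | racemic 2-(4-benzyloxy-3-methoxyphenyl)-6-[3-(tert-butyldimethylsilyloxy)propyl]-8-methoxychroman-4-one | CC(C)(C)[Si](C)(C)OCCCc2cc(OC)c3c(c2)C(=O)CC(c2ccc(OCc4ccccc4)c(OC)c2)O3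
F4 | step 4 | (2S)-2-(4-benzyloxy-3-methoxyphenyl)-6-[3-(tert-butyldimethylsilyloxy)propyl]-8-methoxychroman-4-one | CC(C)(C)[Si](C)(C)OCCCc2cc(OC)c3c(c2)C(=O)C[C@@H](c2ccc(OCc4ccccc4)c(OC)c2)O3
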